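**Plan**
- Retrosynthesis (isochromene numbering C1, O2, C3, C4, C4a, C5–C8, C8a): the acetate is cut first, then O2–C3 (alkyne hydroalkoxylation) and C4–C4a (Sonogashira), which release the dienyne side chain and a bromo-cyclohexenone. The carbocycle is then cut at C6–C7 and C8–C8a in one stroke.
- Enabling feature: in the ring C4a–C5–C6–C7–C8–C8a the C4a=C5 double bond lies between C6 (oxygen-bearing) and C8a (bearing carbon C1). The ring is therefore a [4+2] adduct whose diene termini can be tied by a C1(=O)–O bridge, i.e. a 2-pyrone. C7 (CH3, O) and C8 (O), with cis oxygens, are the ketene acetal of lactic acid.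
- Forward: 4-bromo-2-pyrone and the silyl ketene acetal of the (R)-lactic acid/pivalaldehyde dioxolanone give a bridged lactone, so the carbocycle arises first. Ionic hydrogenation, acetal cleavage, lactone reduction and allylic oxidation lead to the bromo-enone. Sonogashira coupling and 6-endo hydroalkoxylation close the pyran last; acetylation ends the route.
- Stereochemistry: C7 comes from (R)-lactic acid, relayed through the acetal carbon. C8a comes from the endo mode under the lactone bridge. C8 comes from the forced cis fusion of the dioxolane at hydride capture. The side-chain centre comes from (S)-2-methylbutan-1-ol, and the two E alkenes from Wittig and Horner–Wadsworth–Emmons olefinations.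

Key step: step 4

Remark: 4-hydroxy-2H-pyran-2-one, (R)-lactic acid and diethyl [3-(trimethylsilyl)prop-2-yn-1-yl]phosphonate are taken as catalogue compounds; atom labels C1–C8a in the text are those of the isochromene skeleton of the target.

Step 1
Reactants: 1 (R)-lactic acid
Product: 2 (2R,5R)-2-tert-butyl-5-methyl-1,3-dioxolan-4-one
Conditions: pivalaldehyde, TsOH·H2O (cat.), H2SO4 (cat.), pentane, reflux with water separator; crystallisation from pentane/Et2O at −78 °C
Reagents that add atoms: pivalaldehyde CC(C)(C)C=O
Why: Acid-catalysed acetalisation of the α-hydroxy acid with azeotropic removal of water; the new acetal centre forms under equilibrating conditions cis to the methyl group and the cis isomer is freed from the minor trans isomer by low-temperature crystallisation, so that the lactate configuration is copied onto the acetal carbon.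

Step 2
Reactants: 2 (2R,5R)-2-tert-butyl-5-methyl-1,3-dioxolan-4-one
Product: 3 tert-butyl{[(2R)-2-tert-butyl-5-methyl-1,3-dioxol-4-yl]oxy}dimethylsilane
Conditions: LiN(i-Pr)2, THF, −78 °C; then t-BuMe2SiCl, DMPU, −78 → −20 °C
Reagents that add atoms: tert-butyldimethylsilyl chloride CC(C)(C)[Si](C)(C)Cl
Why: Lactone enolisation and O-silylation (silyl ketene acetal formation) at −78 °C, below the temperature at which the enolate fragments; the lactate carbon becomes sp2 and the acetal carbon alone now carries the chirality (self-regeneration of stereocentres).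

Step 3
Reactants: 4 4-hydroxy-2H-pyran-2-one
Product: 5 4-bromo-2H-pyran-2-one
Conditions: PBr3, DMF, Et2O, 0 → 60 °C
Reagents that add atoms: phosphorus tribromide BrP(Br)Br
Why: Vilsmeier-type deoxybromination of a vinylogous carboxylic acid to the vinylogous acyl bromide, the standard route to 4-bromo-2-pyrones; no stereocentre is formed.

Step 4
Reactants: 5 4-bromo-2H-pyran-2-one and 3 tert-butyl{[(2R)-2-tert-butyl-5-methyl-1,3-dioxol-4-yl]oxy}dimethylsilane
Product: 6 endo cycloadduct, (1R,4S)-5-bromo-2-oxabicyclo[2.2.2]oct-5-en-3-one carrying on C7/C8 a cis-fused (2R)-2-tert-butyl-1,3-dioxolane (oxygens syn to the C5=C6 bridge), CH3 on C7 and OSi(t-Bu)Me2 on C8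
Conditions: 3 (1.5 equiv), toluene (1 M), 70 °C, sealed tube, moisture excluded
Reagents that add atoms: none
Why: Thermal inverse-electron-demand Diels–Alder reaction in which the electron-poor 2-pyrone 5 is the 4π component through C3–C6 and the silyl ketene acetal 3 the 2π component, concerted but asynchronous, the bond from the nucleophilic methyl-bearing carbon of 3 to the δ-carbon C6 of the pyrone leading and the bond from the dioxygenated carbon to C3 following, so that the C6–C7 and C8–C8a bonds of the target arise in one event. The closest known reaction type is the cycloaddition of 2-pyrones with enol ethers, silyl enol ethers and ketene acetals to isolable 2-oxabicyclo[2.2.2]oct-5-en-3-ones. The carbocycle (C4a, C5, C6, C7, C8, C8a) is closed in the [4+2] mode, suprafacially on both partners, and the lactone bridge C1(=O)–O kept from the pyrone holds C1 and the C6 oxygen on one face. C7 is set by the acetal carbon of 3, whose tert-butyl group blocks one face of the dioxole (the face selection its enolate shows toward electrophiles); C8a is set by the endo mode, which places the dioxolane oxygens under C4=C5 of the diene and hence anti to the lactone bridge (C8–O trans to C1); the silyl ketal carbon C8 is cis-fused by necessity and the temporary C6 centre is later oxidised away. The step needs regioselectivity (methyl-bearing carbon to C6), secured by the ketene acetal polarisation with two oxygens on the other carbon; endo selectivity, the normal outcome for oxygenated dienophiles with 2-pyrones; and attack at C6 instead of the bromine-bearing C4, secured by the hindrance of the tetrasubstituted nucleophilic carbon.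

Step 5
Reactants: 6 endo cycloadduct (silyl ketal)
Product: 7 (1R,4S,7R,8R)-5-bromo-7-methyl-2-oxabicyclo[2.2.2]oct-5-en-3-one-7,8-diol as its cyclic (S)-2,2-dimethylpropylidene acetal (H in place of the silyloxy group at C8)
Conditions: Et3SiH, Me3SiOTf (20 mol %), CH2Cl2, −78 → −30 °C
Reagents that add atoms: none
Why: Ionic hydrogenation of a lactol silyl ether (Lewis-acid ionisation of the exocyclic silyloxy group to the ring oxocarbenium ion, then hydride transfer from Et3SiH); hydride can only enter from the exo face because the dioxolane must stay cis-fused to the rigid bicycle, which sets C8 with its oxygen cis to the C7 oxygen and trans to C1.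

Step 6
Reactants: 7 acetal lactone
Product: 8 (1R,4S,7R,8R)-5-bromo-7,8-dihydroxy-7-methyl-2-oxabicyclo[2.2.2]oct-5-en-3-one
Conditions: TFA/H2O (4:1), 0 °C → rt
Reagents that add atoms: none
Why: Acid hydrolysis of the alkylidene acetal with release of pivalaldehyde; the bridged lactone and the vinyl bromide tolerate aqueous TFA and the two endo hydroxyls lie on the face opposite the lactone carbonyl, so no translactonisation or stereochemical change is expected.

Step 7
Reactants: 8 (1R,4S,7R,8R)-5-bromo-7,8-dihydroxy-7-methyl-2-oxabicyclo[2.2.2]oct-5-en-3-one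
Product: 9 (1S,2R,5R,6R)-4-bromo-5-(hydroxymethyl)-1-methylcyclohex-3-ene-1,2,6-triol
Conditions: LiAlH4, THF, −20 → 0 °C; aqueous potassium sodium tartrate work-up
Reagents that add atoms: none
Why: Hydride reduction of the lactone to the diol, which frees C1 as CH2OH and C6 as a secondary allylic alcohol; C8a keeps its configuration because the transient aldehyde is reduced faster than it enolises, and the vinyl bromide is inert at this temperature.

Step 8
Reactants: 9 (1S,2R,5R,6R)-4-bromo-5-(hydroxymethyl)-1-methylcyclohex-3-ene-1,2,6-triol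
Product: 10 (4R,5R,6R)-3-bromo-5,6-dihydroxy-4-(hydroxymethyl)-6-methylcyclohex-2-en-1-one
Conditions: activated MnO2 (excess), acetone, rt
Reagents that add atoms: none
Why: Chemoselective MnO2 oxidation of the only allylic alcohol (C6–OH) to the β-bromo-enone; the primary, the non-allylic secondary and the tertiary hydroxyls should remain, and the temporary C6 stereocentre is removed.

Step 9
Reactants: 11 (S)-2-methylbutan-1-ol
Product: 13 (2E,4S)-2,4-dimethylhex-2-enal, via (S)-2-methylbutanal 12 (not isolated)
Conditions: TEMPO (5 mol %), PhI(OAc)2, CH2Cl2, rt; then Ph3P=C(CH3)CHO, toluene, 80 °C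
Reagents that add atoms: 2-(triphenylphosphoranylidene)propanal CC(C=O)=P(c1ccccc1)(c1ccccc1)c1ccccc1
Why: Base-free TEMPO/PhI(OAc)2 oxidation followed in the same flask by Wittig olefination with the formyl-stabilised ylide, which should give the (E)-trisubstituted enal; the stereocentre comes unchanged from the chiral pool.

Step 10
Reactants: 13 (2E,4S)-2,4-dimethylhex-2-enal
Product: 14 trimethyl[(3E,5E,7S)-5,7-dimethylnona-3,5-dien-1-yn-1-yl]silane
Conditions: (EtO)2P(O)CH2C≡CSiMe3, LiN(SiMe3)2, THF, −78 °C → rt
Reagents that add atoms: diethyl [3-(trimethylsilyl)prop-2-yn-1-yl]phosphonate CCOP(=O)(CC#C[Si](C)(C)C)OCC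
Why: Horner–Wadsworth–Emmons olefination with the lithiated propargylic phosphonate, which is (E)-selective for this type of enal and extends the chain to the silyl-protected dienyne.

Step 11
Reactants: 14 trimethyl[(3E,5E,7S)-5,7-dimethylnona-3,5-dien-1-yn-1-yl]silane
Product: 15 (3E,5E,7S)-5,7-dimethylnona-3,5-dien-1-yne
Conditions: K2CO3 (cat.), MeOH, rt
Reagents that add atoms: none
Why: Base-catalysed methanolysis of the alkynyl C–Si bond (protodesilylation) to the terminal alkyne; the alkenes and the stereocentre are untouched.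

Step 12
Reactants: 10 (4R,5R,6R)-3-bromo-5,6-dihydroxy-4-(hydroxymethyl)-6-methylcyclohex-2-en-1-one and 15 (3E,5E,7S)-5,7-dimethylnona-3,5-dien-1-yne
Product: 16 (4R,5R,6R)-3-[(3E,5E,7S)-5,7-dimethylnona-3,5-dien-1-yn-1-yl]-5,6-dihydroxy-4-(hydroxymethyl)-6-methylcyclohex-2-en-1-one
Conditions: PdCl2(PPh3)2 (3 mol %), CuI (6 mol %), Et3N, THF, rt, degassed
Reagents that add atoms: none
Why: Sonogashira coupling: the β-bromo-enone (a vinylogous acyl bromide) undergoes fast oxidative addition to zerovalent palladium at room temperature and the free hydroxyls are tolerated; no stereocentre is affected.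

Step 13
Reactants: 16 (4R,5R,6R)-3-[(3E,5E,7S)-5,7-dimethylnona-3,5-dien-1-yn-1-yl]-5,6-dihydroxy-4-(hydroxymethyl)-6-methylcyclohex-2-en-1-one
Product: 17 (7R,8R,8aR)-3-[(1E,3E,5S)-3,5-dimethylhepta-1,3-dien-1-yl]-7,8-dihydroxy-7-methyl-1,7,8,8a-tetrahydro-6H-isochromen-6-one
Conditions: AuCl(PPh3) (5 mol %), AgOSO2CF3 (5 mol %), CH2Cl2, rt
Reagents that add atoms: none
Why: π-Acid-catalysed 6-endo-dig hydroalkoxylation (cycloisomerisation) of the primary hydroxyl onto the alkyne, as used for 1H-isochromenes; attack at the alkyne carbon remote from the enone is favoured both by the conjugate (1,6) polarisation and by the cation-stabilising dienyl group, while closure through the C8 hydroxyl would give a strained bridged ring.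

Step 14
Reactants: 17 (7R,8R,8aR)-3-[(1E,3E,5S)-3,5-dimethylhepta-1,3-dien-1-yl]-7,8-dihydroxy-7-methyl-1,7,8,8a-tetrahydro-6H-isochromen-6-one
Product: 18 (7R,8R,8aR)-3-[(1E,3E,5S)-3,5-dimethylhepta-1,3-dien-1-yl]-7-hydroxy-7-methyl-6-oxo-1,7,8,8a-tetrahydro-6H-isochromen-8-yl acetate (target)
Conditions: Ac2O, pyridine, CH2Cl2, 0 °C → rt
Reagents that add atoms: acetic anhydride CC(=O)OC(C)=O
Why: Selective O-acylation of the secondary C8 hydroxyl in the presence of the hindered tertiary C7 hydroxyl, under mild conditions without a strong base so that the γ-acidic C8a–H/C8–OAc pair is not driven to elimination.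

**Compound list**
1 | (R)-lactic acid | C[C@@H](O)C(=O)O | starting material
2 | (2R,5R)-2-tert-butyl-5-methyl-1,3-dioxolan-4-one | C[C@H]1O[C@H](OC1=O)C(C)(C)C | intermediate
3 | tert-butyl{[(2R)-2-tert-butyl-5-methyl-1,3-dioxol-4-yl]oxy}dimethylsilane | CC1=C(O[Si](C)(C)C(C)(C)C)O[C@H](C(C)(C)C)O1 | intermediate
4 | 4-hydroxy-2H-pyran-2-one | O=C1C=C(O)C=CO1 | starting material
5 | 4-bromo-2H-pyran-2-one | O=C1C=C(Br)C=CO1 | intermediate
6 | endo cycloadduct: (1R,4S)-5-bromo-2-oxabicyclo[2.2.2]oct-5-en-3-one with a (2R)-2-tert-butyl-1,3-dioxolane cis-fused at C7/C8 (oxygens syn to C5=C6), CH3 on C7, OSi(t-Bu)Me2 on C8 | O=C1O[C@@H]2C=C(Br)[C@H]1[C@@]3(O[Si](C)(C)C(C)(C)C)O[C@H](C(C)(C)C)O[C@@]23C | intermediate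
7 | 7,8-O-[(S)-2,2-dimethylpropylidene] acetal of (1R,4S,7R,8R)-5-bromo-7,8-dihydroxy-7-methyl-2-oxabicyclo[2.2.2]oct-5-en-3-one | O=C1O[C@@H]2C=C(Br)[C@H]1[C@H]3O[C@H](C(C)(C)C)O[C@@]23C | intermediate
8 | (1R,4S,7R,8R)-5-bromo-7,8-dihydroxy-7-methyl-2-oxabicyclo[2.2.2]oct-5-en-3-one | O=C1O[C@@H]2C=C(Br)[C@H]1[C@@H](O)[C@@]2(C)O | intermediate
9 | (1S,2R,5R,6R)-4-bromo-5-(hydroxymethyl)-1-methylcyclohex-3-ene-1,2,6-triol | OC[C@H]1C(Br)=C[C@@H](O)[C@](C)(O)[C@@H]1O | intermediate
10 | (4R,5R,6R)-3-bromo-5,6-dihydroxy-4-(hydroxymethyl)-6-methylcyclohex-2-en-1-one | BrC1=CC(=O)[C@](C)(O)[C@H](O)[C@H]1CO | intermediate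
11 | (S)-2-methylbutan-1-ol | CC[C@H](C)CO | starting material
12 | (S)-2-methylbutanal | CC[C@H](C)C=O | intermediate
13 | (2E,4S)-2,4-dimethylhex-2-enal | CC[C@H](C)/C=C(C)/C=O | intermediate
14 | trimethyl[(3E,5E,7S)-5,7-dimethylnona-3,5-dien-1-yn-1-yl]silane | CC[C@H](C)/C=C(C)/C=C/C#C[Si](C)(C)C | intermediate
15 | (3E,5E,7S)-5,7-dimethylnona-3,5-dien-1-yne | CC[C@H](C)/C=C(C)/C=C/C#C | intermediate
16 | (4R,5R,6R)-3-[(3E,5E,7S)-5,7-dimethylnona-3,5-dien-1-yn-1-yl]-5,6-dihydroxy-4-(hydroxymethyl)-6-methylcyclohex-2-en-1-one | CC[C@H](C)/C=C(C)/C=C/C#CC1=CC(=O)[C@](C)(O)[C@H](O)[C@H]1CO | intermediate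
17 | (7R,8R,8aR)-3-[(1E,3E,5S)-3,5-dimethylhepta-1,3-dien-1-yl]-7,8-dihydroxy-7-methyl-1,7,8,8a-tetrahydro-6H-isochromen-6-one | CC[C@H](C)/C=C(C)/C=C/C1=CC2=CC(=O)[C@](C)(O)[C@H](O)[C@H]2CO1 | intermediate
18 | (7R,8R,8aR)-3-[(1E,3E,5S)-3,5-dimethylhepta-1,3-dien-1-yl]-7-hydroxy-7-methyl-6-oxo-1,7,8,8a-tetrahydro-6H-isochromen-8-yl acetate | CC[C@H](C)/C=C(C)/C=C/C1=CC2=CC(=O)[C@](C)(O)[C@H](OC(C)=O)[C@H]2CO1 | target

Total step count: 14. Longest linear sequence: 10 steps (steps 1, 2, 4, 5, 6, 7, 8, 12, 13, 14).

**Steps most likely to fail**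

Step 4. The cycloaddition may be too slow below the temperature at which the bridged lactone loses CO2 by retro-[4+2], or may divert into conjugate addition with silyl transfer and no ring closure; endo selectivity may also erode on heating. The fallback sets out from 4 and comes back at 6. Compound 4 is brominated at C3 with N-bromosuccinimide in MeCN to 3-bromo-4-hydroxy-2H-pyran-2-one F1, which PBr3/DMF converts into 3,4-dibromo-2H-pyran-2-one F2. The 3-bromo substituent lowers the LUMO of the diene, so the cycloaddition with 3 should proceed near room temperature to the dibromo cycloadduct F3. Bu3SnH with AIBN then removes only the tertiary bridgehead bromine next to the lactone carbonyl to give 6; retention is enforced at the bridgehead and the vinylic bromine is far less reactive.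

Step 5. Ionisation may take place at the acetal carbon or at the ring C8–O bond instead of at the exocyclic silyloxy group, which would lead to loss of the pivalaldehyde acetal and to a C8 ketone instead of hydride capture. The fallback sets out from 6 and comes back at 8. Aqueous HF in MeCN cleaves the silyl ketal on purpose; the hemiketal collapses with loss of pivalaldehyde to (1R,4S,7S)-5-bromo-7-hydroxy-7-methyl-2-oxabicyclo[2.2.2]oct-5-ene-3,8-dione F4. The tertiary hydroxyl is silylated with Et3SiOTf and 2,6-lutidine to the triethylsilyl ether F5. LiBH(s-Bu)3 in THF at −78 °C should then deliver hydride to the C8 ketone from the face opposite the neighbouring silyloxy group, giving (1R,4S,7R,8R)-5-bromo-8-hydroxy-7-methyl-7-[(triethylsilyl)oxy]-2-oxabicyclo[2.2.2]oct-5-en-3-one F6 with the two oxygens cis. HF·pyridine removes the silyl group to give 8.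

Step 13. Ring closure may go astray through 5-exo attack or through the secondary C8 hydroxyl, or the polyene may degrade under the π-acid. The fallback sets out from 16 and comes back at 17. Pyrrolidine in THF adds in the conjugate (1,6) sense to the ynenone to give the vinylogous amide (4R,5R,6R)-3-[(3E,5E,7S)-5,7-dimethyl-2-(pyrrolidin-1-yl)nona-1,3,5-trien-1-yl]-5,6-dihydroxy-4-(hydroxymethyl)-6-methylcyclohex-2-en-1-one F7, so that the oxygen-accepting carbon is fixed by polarity alone. Brief treatment with aqueous acetic acid then exchanges the amine for the primary hydroxyl by addition–elimination at that carbon and closes the pyran ring to 17.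

**Further compounds**
F1 | step 4 | 3-bromo-4-hydroxy-2H-pyran-2-one | O=C1OC=CC(O)=C1Br
F2 | step 4 | 3,4-dibromo-2H-pyran-2-one | O=C1OC=CC(Br)=C1Br
F3 | step 4 | dibromo cycloadduct (compound 6 with bromine at the bridgehead C4) | O=C1O[C@@H]2C=C(Br)[C@@]1(Br)[C@@]3(O[Si](C)(C)C(C)(C)C)O[C@H](C(C)(C)C)O[C@@]23C
F4 | step 5 | (1R,4S,7S)-5-bromo-7-hydroxy-7-methyl-2-oxabicyclo[2.2.2]oct-5-ene-3,8-dione | O=C1O[C@@H]2C=C(Br)[C@H]1C(=O)[C@@]2(C)O
F5 | step 5 | (1R,4S,7S)-5-bromo-7-methyl-7-[(triethylsilyl)oxy]-2-oxabicyclo[2.2.2]oct-5-ene-3,8-dione | O=C1O[C@@H]2C=C(Br)[C@H]1C(=O)[C@@]2(C)O[Si](CC)(CC)CC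
F6 | step 5 | (1R,4S,7R,8R)-5-bromo-8-hydroxy-7-methyl-7-[(triethylsilyl)oxy]-2-oxabicyclo[2.2.2]oct-5-en-3-one | O=C1O[C@@H]2C=C(Br)[C@H]1[C@@H](O)[C@@]2(C)O[Si](CC)(CC)CC
F7 | step 13 | (4R,5R,6R)-3-[(3E,5E,7S)-5,7-dimethyl-2-(pyrrolidin-1-yl)nona-1,3,5-trien-1-yl]-5,6-dihydroxy-4-(hydroxymethyl)-6-methylcyclohex-2-en-1-one | CC[C@H](C)/C=C(C)/C=C/C(=CC1=CC(=O)[C@](C)(O)[C@H](O)[C@H]1CO)N1CCCC1
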